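**Retrosynthetic overview** (tetralone numbering: C1 ketone, C3 carbinol, C5 pyranyl, C6 3-methylbutyl, C8 phenol; pyranone atoms primed)
1. Feature: pyranone carbon C6' on C5 is an aryl carboxyl carbon in disguise and lies ortho to C4a, whose chain C4–C3 carries the C3 oxygen. Carboxyl carbon and O3 can therefore be tied into a six-membered lactone ring (C6', C5, C4a, C4, C3, O), a 3,4-dihydroisocoumarin.
2. Key disconnection: that lactone is cut at C4a–C4 and at O–C(=O), giving 4-methoxy-2-(3-methylbutyl)benzoic acid and (S)-2-[2-(benzyloxy)ethyl]oxirane (carboxylate-directed palladium C–H alkylation).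
3. The lactone is then the acyl donor for the dienolate of 2,2,6-trimethyl-4H-1,3-dioxin-4-one (C6'–C5' bond), which frees O3; thermolysis closes the pyranone.
4. The cyclohexanone ring is closed last at C1–C8a by Friedel–Crafts acylation; C1 is oxidised to the acid while the lactone is still intact.
5. Ring order: benzene ring (bought), temporary lactone ring, pyranone ring, cyclohexanone ring; C3 comes from the resolved epoxide.

Key step: step 5

Assumption: the (S,S)-cobalt salen catalyst is taken to consume the (R)-epoxide, as is usual for alkyl-substituted terminal epoxides; the configuration of recovered 8 is checked before use and the enantiomeric catalyst is taken if the sense is opposite.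

**Route**

Step 1
Reactants: 1 4-methoxy-2-methylbenzoic acid; 2 1-bromo-2-methylpropane
Product: 4 4-methoxy-2-(3-methylbutyl)benzoic acid, via dilithium dianion 3 (not isolated)
Conditions: LiN(iPr)2 (2.2 equiv), THF, −78 to 0 °C; then 2 (1.3 equiv), −78 °C to rt; aq. HCl
Reagents that add atoms: none
Why: Lateral (benzylic) lithiation of the lithium ortho-toluate gives dianion 3, whose benzylic carbanion is alkylated by the primary bromide in an SN2 reaction while the carboxyl group stays protected as its lithium salt.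

Step 2
Reactants: 5 but-3-en-1-ol
Product: 6 4-(benzyloxy)but-1-ene
Conditions: NaH, BnBr, Bu4NI (cat.), THF, 0 °C to rt
Reagents that add atoms: benzyl bromide, BrCc1ccccc1
Why: Williamson ether synthesis of the primary alkoxide; the benzyl ether is chosen because it is inert to palladium diacetate in hot hexafluoropropan-2-ol.

Step 3
Reactants: 6 4-(benzyloxy)but-1-ene
Product: 7 rac-2-[2-(benzyloxy)ethyl]oxirane
Conditions: mCPBA, CH2Cl2, 0 °C to rt
Reagents that add atoms: 3-chloroperoxybenzoic acid (mCPBA), OOC(=O)c1cccc(Cl)c1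
Why: Prilezhaev epoxidation of the monosubstituted alkene by the peracid, which gives the racemic epoxide.

Step 4
Reactants: 7 rac-2-[2-(benzyloxy)ethyl]oxirane
Product: 8 (S)-2-[2-(benzyloxy)ethyl]oxirane
Conditions: (S,S)-(salen)Co(OAc) (0.5 mol%), H2O (0.55 equiv), THF (minimal), 0 °C to rt; distillation
Reagents that add atoms: none
Why: Jacobsen hydrolytic kinetic resolution: the trivalent cobalt salen acetate (salen = N,N'-bis(3,5-di-tert-butylsalicylidene)-1,2-cyclohexanediamine) hydrolyses the (R)-epoxide much faster by cooperative activation of epoxide and water, so the unreacted (S)-epoxide 8, which carries the future C3 stereocentre, should be recovered in high enantiomeric purity when the reaction is run slightly past half conversion.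

Step 5
Reactants: 4 4-methoxy-2-(3-methylbutyl)benzoic acid; 8 (S)-2-[2-(benzyloxy)ethyl]oxirane
Product: 10 (3R)-3-[2-(benzyloxy)ethyl]-6-methoxy-8-(3-methylbutyl)-3,4-dihydro-1H-isochromen-1-one, via hydroxy acid 9 (not isolated)
Conditions: Pd(OAc)2 (5 mol%), N-acetyl-L-tert-leucine (10 mol%), KOAc (1.0 equiv), 8 (1.5 equiv), (CF3)2CHOH, 75 °C
Reagents that add atoms: none
Why: Carboxylate-assisted concerted metalation–deprotonation at the only free ortho C–H of the potassium salt of 4 (the carbon that becomes C4a) gives a five-membered aryl–palladium carboxylate, whose aryl–Pd bond attacks the coordinated epoxide at its unsubstituted CH2 in an SN2-type, redox-neutral opening (palladium stays divalent) to form C4a–C4; protonolysis releases hydroxy acid 9. The closest known reaction type is the ortho C–H alkylation of benzoic acids with terminal epoxides, catalysed by palladium diacetate and a mono-N-protected amino acid, which gives 3-substituted 3,4-dihydroisocoumarins. The lactone ring closes by 6-exo-trig acyl substitution of the C3 hydroxyl on the neighbouring carboxyl group with loss of water. No stereocentre is created: the C3–O bond of the epoxide is never broken, so its geometry is carried over unchanged and the descriptor changes from S to R only because the CIP priorities of the two carbon substituents swap. Site selectivity is needed on the arene and on the epoxide: the 3-methylbutyl group blocks the second ortho position, so only one palladacycle can form and double alkylation is excluded, and sterics steer attack away from the substituted epoxide carbon.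

Step 6
Reactants: 10 (3R)-3-[2-(benzyloxy)ethyl]-6-methoxy-8-(3-methylbutyl)-3,4-dihydro-1H-isochromen-1-one
Product: 11 (3R)-3-(2-hydroxyethyl)-6-methoxy-8-(3-methylbutyl)-3,4-dihydro-1H-isochromen-1-one
Conditions: H2 (1 atm), Pd/C (10%), EtOAc, rt
Reagents that add atoms: none
Why: Heterogeneous hydrogenolysis of the benzyl ether, placed here because no pyranone double bond is yet present and the homobenzylic lactone C–O bond is not cleaved.

Step 7
Reactants: 11 (3R)-3-(2-hydroxyethyl)-6-methoxy-8-(3-methylbutyl)-3,4-dihydro-1H-isochromen-1-one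
Product: 12 2-[(3R)-6-methoxy-8-(3-methylbutyl)-1-oxo-3,4-dihydro-1H-isochromen-3-yl]acetic acid
Conditions: TEMPO (20 mol%), PhI(OAc)2 (2.5 equiv), MeCN/H2O 1:1, rt
Reagents that add atoms: water, O
Why: Oxoammonium (TEMPO) oxidation of the primary alcohol to the aldehyde and of its hydrate to the acid under near-neutral conditions, so the β-acyloxy aldehyde is not exposed to base; C1 reaches the acid level before any pyranone or β-hydroxy ketone exists.

Step 8
Reactants: 12 2-[(3R)-6-methoxy-8-(3-methylbutyl)-1-oxo-3,4-dihydro-1H-isochromen-3-yl]acetic acid; 13 2,2,6-trimethyl-4H-1,3-dioxin-4-one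
Product: 15 (3R)-4-{2-[2-(2,2-dimethyl-4-oxo-4H-1,3-dioxin-6-yl)acetyl]-5-methoxy-3-(3-methylbutyl)phenyl}-3-hydroxybutanoic acid, via lithium dienolate 14 (not isolated)
Conditions: 13 (3.6 equiv), LiN(SiMe3)2 (3.4 equiv), THF, −78 °C; then 12, −78 to −30 °C; AcOH
Reagents that add atoms: none
Why: Crossed Claisen-type acylation of the γ-carbon of dienolate 14 by the lactone: the first equivalent only forms the inert lithium carboxylate, the second attacks the planar, non-enolisable aryl lactone carbonyl from its open face, and the third removes the product as its stabilised enolate, which drives collapse of the tetrahedral adduct and frees the C3 alkoxide; the dioxinone is kept in slight excess over the amide base so that no stronger base remains to deprotonate benzylic C4.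

Step 9
Reactants: 15 (3R)-4-{2-[2-(2,2-dimethyl-4-oxo-4H-1,3-dioxin-6-yl)acetyl]-5-methoxy-3-(3-methylbutyl)phenyl}-3-hydroxybutanoic acid
Product: 17 (3R)-3-hydroxy-4-[2-(4-hydroxy-2-oxo-2H-pyran-6-yl)-5-methoxy-3-(3-methylbutyl)phenyl]butanoic acid, via acylketene 16 (not isolated)
Conditions: PhMe (0.01 M), 110 °C
Reagents that add atoms: none
Why: Thermal retro-hetero-Diels–Alder loss of acetone from the dioxinone gives acylketene 16, which is trapped by the enol oxygen of the aryl ketone in a six-membered closure and tautomerises to the 4-hydroxy-2-pyranone; high dilution suppresses intermolecular capture by the free hydroxyl and carboxyl groups.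

Step 10
Reactants: 17 (3R)-3-hydroxy-4-[2-(4-hydroxy-2-oxo-2H-pyran-6-yl)-5-methoxy-3-(3-methylbutyl)phenyl]butanoic acid
Product: 19 (3R)-4-[2-(4-hydroxy-2-oxo-2H-pyran-6-yl)-5-methoxy-3-(3-methylbutyl)phenyl]-3-[(triisopropylsilyl)oxy]butanoic acid, via tris-silyl derivative 18 (not isolated)
Conditions: TIPSOTf (3.5 equiv), 2,6-lutidine, CH2Cl2, 0 °C to rt; then K2CO3, MeOH/H2O, rt; aq. citric acid
Reagents that add atoms: triisopropylsilyl trifluoromethanesulfonate, CC(C)[Si](C(C)C)(C(C)C)OS(=O)(=O)C(F)(F)F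
Why: Exhaustive silylation with the silyl triflate followed by selective solvolysis: the silyl ester and the pyranyl silyl ether (a vinylogous silyl ester) are cleaved by carbonate in aqueous methanol, while the secondary alkyl triisopropylsilyl ether is stable.

Step 11
Reactants: 19 (3R)-4-[2-(4-hydroxy-2-oxo-2H-pyran-6-yl)-5-methoxy-3-(3-methylbutyl)phenyl]-3-[(triisopropylsilyl)oxy]butanoic acid
Product: 22 (3R)-5-(4-hydroxy-2-oxo-2H-pyran-6-yl)-8-methoxy-6-(3-methylbutyl)-3-[(triisopropylsilyl)oxy]-3,4-dihydronaphthalen-1(2H)-one, via bis-trifluoroacetyl mixed anhydride 20 (not isolated), via pyranyl trifluoroacetate 21 (not isolated)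
Conditions: (CF3CO)2O (3 equiv), CH2Cl2, 0 °C; CF3CO2H (10 equiv), 0 °C to rt; then MeOH, aq. NaHCO3, 0 °C
Reagents that add atoms: none
Why: Intramolecular Friedel–Crafts acylation through the mixed trifluoroacetic anhydride: the acylium equivalent attacks C8a, the only ring carbon within reach of the chain and one activated by the ortho methoxy and para alkyl groups, and closes the six-membered ketone ring, while the pyranone hydroxyl is masked in situ as its trifluoroacetate (removed by methanolysis) and the bulky silyl ether keeps the C3 oxygen from ionising or eliminating.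

Step 12
Reactants: 22 (3R)-5-(4-hydroxy-2-oxo-2H-pyran-6-yl)-8-methoxy-6-(3-methylbutyl)-3-[(triisopropylsilyl)oxy]-3,4-dihydronaphthalen-1(2H)-one
Product: 23 (3R)-8-hydroxy-5-(4-hydroxy-2-oxo-2H-pyran-6-yl)-6-(3-methylbutyl)-3-[(triisopropylsilyl)oxy]-3,4-dihydronaphthalen-1(2H)-one
Conditions: BCl3 (4 equiv), CH2Cl2, −78 to −20 °C; pH 7 buffer
Reagents that add atoms: none
Why: Chelation-assisted Lewis-acid ether cleavage: BCl3 binds the C1 carbonyl and the peri C8 methoxy oxygen and chloride removes the methyl group at low temperature, which the silyl ether and the pyranone tolerate.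

Step 13
Reactants: 23 (3R)-8-hydroxy-5-(4-hydroxy-2-oxo-2H-pyran-6-yl)-6-(3-methylbutyl)-3-[(triisopropylsilyl)oxy]-3,4-dihydronaphthalen-1(2H)-one
Product: 24 (3R)-3,8-dihydroxy-5-(4-hydroxy-2-oxo-2H-pyran-6-yl)-6-(3-methylbutyl)-3,4-dihydronaphthalen-1(2H)-one
Conditions: HF·pyridine, pyridine, THF, 0 °C to rt
Reagents that add atoms: none
Why: Fluoride-mediated desilylation under buffered, weakly acidic conditions, chosen because base would dehydrate the β-hydroxy ketone to a naphthol by E1cB elimination; the C3 configuration is untouched.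

**Compound list**
1 | 4-methoxy-2-methylbenzoic acid | Cc1cc(OC)ccc1C(=O)O | starting material
2 | 1-bromo-2-methylpropane | CC(C)CBr | starting material
3 | dilithium dianion of 1 (lithium 2-(lithiomethyl)-4-methoxybenzoate) | [Li+].[Li+].[CH2-]c1cc(OC)ccc1C(=O)[O-] | intermediate
4 | 4-methoxy-2-(3-methylbutyl)benzoic acid | CC(C)CCc1cc(OC)ccc1C(=O)O | intermediate
5 | but-3-en-1-ol | C=CCCO | starting material
6 | 4-(benzyloxy)but-1-ene | C=CCCOCc1ccccc1 | intermediate
7 | rac-2-[2-(benzyloxy)ethyl]oxirane | C1OC1CCOCc1ccccc1 | intermediate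
8 | (S)-2-[2-(benzyloxy)ethyl]oxirane | C1[C@@H](O1)CCOCc1ccccc1 | intermediate
9 | 2-[(2R)-4-(benzyloxy)-2-hydroxybutyl]-4-methoxy-6-(3-methylbutyl)benzoic acid | CC(C)CCc1cc(OC)cc(C[C@@H](O)CCOCc2ccccc2)c1C(=O)O | intermediate
10 | (3R)-3-[2-(benzyloxy)ethyl]-6-methoxy-8-(3-methylbutyl)-3,4-dihydro-1H-isochromen-1-one | CC(C)CCc1cc(OC)cc2c1C(=O)O[C@@H](CCOCc1ccccc1)C2 | intermediate
11 | (3R)-3-(2-hydroxyethyl)-6-methoxy-8-(3-methylbutyl)-3,4-dihydro-1H-isochromen-1-one | CC(C)CCc1cc(OC)cc2c1C(=O)O[C@@H](CCO)C2 | intermediate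
12 | 2-[(3R)-6-methoxy-8-(3-methylbutyl)-1-oxo-3,4-dihydro-1H-isochromen-3-yl]acetic acid | CC(C)CCc1cc(OC)cc2c1C(=O)O[C@@H](CC(=O)O)C2 | intermediate
13 | 2,2,6-trimethyl-4H-1,3-dioxin-4-one | CC1=CC(=O)OC(C)(C)O1 | starting material
14 | lithium dienolate of 13 (lithium 2,2-dimethyl-6-methylidene-6H-1,3-dioxin-4-olate) | [Li+].C=C1C=C([O-])OC(C)(C)O1 | intermediate
15 | (3R)-4-{2-[2-(2,2-dimethyl-4-oxo-4H-1,3-dioxin-6-yl)acetyl]-5-methoxy-3-(3-methylbutyl)phenyl}-3-hydroxybutanoic acid | CC(C)CCc1cc(OC)cc(C[C@@H](O)CC(=O)O)c1C(=O)CC1=CC(=O)OC(C)(C)O1 | intermediate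
16 | (3R)-4-[2-(3,5-dioxopent-4-enoyl)-5-methoxy-3-(3-methylbutyl)phenyl]-3-hydroxybutanoic acid (acylketene) | CC(C)CCc1cc(OC)cc(C[C@@H](O)CC(=O)O)c1C(=O)CC(=O)C=C=O | intermediate
17 | (3R)-3-hydroxy-4-[2-(4-hydroxy-2-oxo-2H-pyran-6-yl)-5-methoxy-3-(3-methylbutyl)phenyl]butanoic acid | CC(C)CCc1cc(OC)cc(C[C@@H](O)CC(=O)O)c1-c1cc(O)cc(=O)o1 | intermediate
18 | triisopropylsilyl (3R)-4-{5-methoxy-3-(3-methylbutyl)-2-[2-oxo-4-(triisopropylsilyloxy)-2H-pyran-6-yl]phenyl}-3-[(triisopropylsilyl)oxy]butanoate | CC(C)CCc1cc(OC)cc(C[C@@H](O[Si](C(C)C)(C(C)C)C(C)C)CC(=O)O[Si](C(C)C)(C(C)C)C(C)C)c1-c1cc(O[Si](C(C)C)(C(C)C)C(C)C)cc(=O)o1 | intermediate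
19 | (3R)-4-[2-(4-hydroxy-2-oxo-2H-pyran-6-yl)-5-methoxy-3-(3-methylbutyl)phenyl]-3-[(triisopropylsilyl)oxy]butanoic acid | CC(C)CCc1cc(OC)cc(C[C@@H](O[Si](C(C)C)(C(C)C)C(C)C)CC(=O)O)c1-c1cc(O)cc(=O)o1 | intermediate
20 | (3R)-4-{5-methoxy-3-(3-methylbutyl)-2-[2-oxo-4-(trifluoroacetoxy)-2H-pyran-6-yl]phenyl}-3-[(triisopropylsilyl)oxy]butanoic trifluoroacetic anhydride | CC(C)CCc1cc(OC)cc(C[C@@H](O[Si](C(C)C)(C(C)C)C(C)C)CC(=O)OC(=O)C(F)(F)F)c1-c1cc(OC(=O)C(F)(F)F)cc(=O)o1 | intermediate
21 | (3R)-8-methoxy-6-(3-methylbutyl)-5-[2-oxo-4-(trifluoroacetoxy)-2H-pyran-6-yl]-3-[(triisopropylsilyl)oxy]-3,4-dihydronaphthalen-1(2H)-one | CC(C)CCc1cc(OC)c2c(c1-c1cc(OC(=O)C(F)(F)F)cc(=O)o1)C[C@@H](O[Si](C(C)C)(C(C)C)C(C)C)CC2=O | intermediate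
22 | (3R)-5-(4-hydroxy-2-oxo-2H-pyran-6-yl)-8-methoxy-6-(3-methylbutyl)-3-[(triisopropylsilyl)oxy]-3,4-dihydronaphthalen-1(2H)-one | CC(C)CCc1cc(OC)c2c(c1-c1cc(O)cc(=O)o1)C[C@@H](O[Si](C(C)C)(C(C)C)C(C)C)CC2=O | intermediate
23 | (3R)-8-hydroxy-5-(4-hydroxy-2-oxo-2H-pyran-6-yl)-6-(3-methylbutyl)-3-[(triisopropylsilyl)oxy]-3,4-dihydronaphthalen-1(2H)-one | CC(C)CCc1cc(O)c2c(c1-c1cc(O)cc(=O)o1)C[C@@H](O[Si](C(C)C)(C(C)C)C(C)C)CC2=O | intermediate
24 | (3R)-3,8-dihydroxy-5-(4-hydroxy-2-oxo-2H-pyran-6-yl)-6-(3-methylbutyl)-3,4-dihydronaphthalen-1(2H)-one | CC(C)CCc1cc(O)c2c(c1-c1cc(O)cc(=O)o1)C[C@@H](O)CC2=O | target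

**Step count**
Total: 13 steps. Longest linear sequence: 12 steps (steps 2 to 13, from but-3-en-1-ol 5 to 24).

**Steps most likely to fail**

Step 8. Acyl transfer from the electron-rich, doubly ortho-flanked lactone may be too slow at the low temperatures at which dienolate 14 survives, so that the dienolate decays or proton transfer takes over. The fallback sets out from 12 and uses a harder, thermally robust nucleophile with a different ring closure. Methyl acetoacetate is converted with NaH and then n-BuLi (THF, 0 °C) into the sodium lithium dianion of methyl acetoacetate F1. An excess of it, at 0 °C to rt, should be acylated at its γ-carbon by the lactone to give (3R)-3-hydroxy-4-[5-methoxy-2-(5-methoxy-3,5-dioxopentanoyl)-3-(3-methylbutyl)phenyl]butanoic acid F2. Warming F2 with DBU in toluene closes the 4-hydroxy-2-pyranone by lactonisation with loss of methanol, and the route is rejoined at 17.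

Step 11. Protic acid may strip the silyl ether or promote loss of the C3 oxygen by β-elimination and aromatisation during or after ring closure. The fallback sets out from 19 and replaces the protic mixed-anhydride closure by an acid-chloride closure without added acid, with the pyranone hydroxyl covalently masked.
- Pivaloyl chloride and pyridine (CH2Cl2, 0 °C) give the bis-pivaloylated compound, pivalic (3R)-4-{5-methoxy-3-(3-methylbutyl)-2-[2-oxo-4-(pivaloyloxy)-2H-pyran-6-yl]phenyl}-3-[(triisopropylsilyl)oxy]butanoic anhydride F3.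
- Aqueous pyridine hydrolyses its mixed anhydride to (3R)-4-{5-methoxy-3-(3-methylbutyl)-2-[2-oxo-4-(pivaloyloxy)-2H-pyran-6-yl]phenyl}-3-[(triisopropylsilyl)oxy]butanoic acid F4.
- Oxalyl chloride with catalytic DMF gives (3R)-4-{5-methoxy-3-(3-methylbutyl)-2-[2-oxo-4-(pivaloyloxy)-2H-pyran-6-yl]phenyl}-3-[(triisopropylsilyl)oxy]butanoyl chloride F5.
- Dissolving F5 in hexafluoropropan-2-ol at rt (a known catalyst-free intramolecular Friedel–Crafts acylation promoted by the hydrogen-bond-donor solvent) should give (3R)-8-methoxy-6-(3-methylbutyl)-5-[2-oxo-4-(pivaloyloxy)-2H-pyran-6-yl]-3-[(triisopropylsilyl)oxy]-3,4-dihydronaphthalen-1(2H)-one F6.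
- Brief methanolysis (MeOH, catalytic K2CO3, 0 °C) of the vinylogous anhydride returns the route at 22.

Step 5. C–H cleavage at the ortho position may stall on this donor-substituted, ortho-alkylated benzoate, or the epoxide may be consumed by the acidic solvent before it couples. The fallback sets out from 4 and keeps the same bond disconnection but changes directing group and metal. Oxalyl chloride with catalytic DMF gives 4-methoxy-2-(3-methylbutyl)benzoyl chloride F7, which acylates quinolin-8-amine (Et3N, DMAP, CH2Cl2) to give 4-methoxy-2-(3-methylbutyl)-N-(quinolin-8-yl)benzamide F8. The bidentate amide then directs a known nickel-catalysed ortho C–H coupling with epoxide 8 (Ni(OAc)2, divalent nickel, diglyme, about 140 °C). Ring opening occurs at the terminal epoxide carbon, and the resulting alkoxide displaces quinolin-8-amine from the amide, so lactone 10 is reached directly with C3 unchanged.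

**Further compounds**
F1 | step 8 | sodium lithium dianion of methyl acetoacetate | [Na+].[Li+].[CH2-]C([O-])=CC(=O)OC
F2 | step 8 | (3R)-3-hydroxy-4-[5-methoxy-2-(5-methoxy-3,5-dioxopentanoyl)-3-(3-methylbutyl)phenyl]butanoic acid | CC(C)CCc1cc(OC)cc(C[C@@H](O)CC(=O)O)c1C(=O)CC(=O)CC(=O)OC
F3 | step 11 | pivalic (3R)-4-{5-methoxy-3-(3-methylbutyl)-2-[2-oxo-4-(pivaloyloxy)-2H-pyran-6-yl]phenyl}-3-[(triisopropylsilyl)oxy]butanoic anhydride | CC(C)CCc1cc(OC)cc(C[C@@H](O[Si](C(C)C)(C(C)C)C(C)C)CC(=O)OC(=O)C(C)(C)C)c1-c1cc(OC(=O)C(C)(C)C)cc(=O)o1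
F4 | step 11 | (3R)-4-{5-methoxy-3-(3-methylbutyl)-2-[2-oxo-4-(pivaloyloxy)-2H-pyran-6-yl]phenyl}-3-[(triisopropylsilyl)oxy]butanoic acid | CC(C)CCc1cc(OC)cc(C[C@@H](O[Si](C(C)C)(C(C)C)C(C)C)CC(=O)O)c1-c1cc(OC(=O)C(C)(C)C)cc(=O)o1
F5 | step 11 | (3R)-4-{5-methoxy-3-(3-methylbutyl)-2-[2-oxo-4-(pivaloyloxy)-2H-pyran-6-yl]phenyl}-3-[(triisopropylsilyl)oxy]butanoyl chloride | CC(C)CCc1cc(OC)cc(C[C@@H](O[Si](C(C)C)(C(C)C)C(C)C)CC(=O)Cl)c1-c1cc(OC(=O)C(C)(C)C)cc(=O)o1
F6 | step 11 | (3R)-8-methoxy-6-(3-methylbutyl)-5-[2-oxo-4-(pivaloyloxy)-2H-pyran-6-yl]-3-[(triisopropylsilyl)oxy]-3,4-dihydronaphthalen-1(2H)-one | CC(C)CCc1cc(OC)c2c(c1-c1cc(OC(=O)C(C)(C)C)cc(=O)o1)C[C@@H](O[Si](C(C)C)(C(C)C)C(C)C)CC2=O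
F7 | step 5 | 4-methoxy-2-(3-methylbutyl)benzoyl chloride | CC(C)CCc1cc(OC)ccc1C(=O)Cl
F8 | step 5 | 4-methoxy-2-(3-methylbutyl)-N-(quinolin-8-yl)benzamide | CC(C)CCc1cc(OC)ccc1C(=O)Nc1cccc2cccnc12
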